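**Plan**

Numbering runs from C1 (on the guaiacyl ring, ring A) to C7 (on the 4-hydroxyphenyl ring, ring B). The retrosynthesis cuts C3–C4 (C-acylation of a C4–C7 methyl ketone by a feruloyl donor), then turns C7–O back into C7–B, then cuts the C7–aryl bond.
Enabling feature: C7 is a secondary benzylic carbinol carbon that carries ring B, the pattern produced when an aryl group moves from boron to an α-oxygenated carbanion and the C–B bond is oxidised afterwards.
Forward order: a C4–C7 carbamate with C5 masked as a dioxolane is lithiated at C7 and joined to the ring B boronic ester (C7–aryl first). Oxidation, O7 silylation and ketal cleavage give the methyl ketone, whose kinetic enolate is acylated at C4 by the ring A cinnamoyl imidazolide (C3–C4 second); desilylation ends the route. No ring is formed.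
Stereochemistry: (+)-sparteine selects the pro-R proton at C7. Trapping by boron with retention, aryl shift with inversion and C–B oxidation with retention turn this into 7S; the E C1=C2 alkene is brought in with ferulic acid.

Key step: step 4

Assumption: the enol of the 1,3-diketone equilibrates with its diketo and chelated-enol tautomers, so the enol position and C3=C4 geometry written for the target are one depiction of the diketone and need no separate control; C7 is the only stereocentre to be set.

**Route**

Step 1
Reactants: 1 ethyl 2-(2-methyl-1,3-dioxolan-2-yl)acetate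
Product: 2 2-(2-methyl-1,3-dioxolan-2-yl)ethanol
Conditions: LiAlH4, Et2O, 0 °C → rt; Na2SO4·10H2O quench
Reagents that add atoms: none
Why: Hydride reduction of the ester by LiAlH4 (ester to primary alcohol) should be clean because the dioxolane is inert to basic hydride and no other reducible group is present.

Step 2
Reactants: 2 2-(2-methyl-1,3-dioxolan-2-yl)ethanol; 3 N,N-diisopropylcarbamoyl chloride
Product: 4 2-(2-methyl-1,3-dioxolan-2-yl)ethyl N,N-diisopropylcarbamate
Conditions: NaH, THF, 0 °C; then 3, reflux
Reagents that add atoms: none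
Why: O-Carbamoylation of the sodium alkoxide by the carbamoyl chloride (nucleophilic acyl substitution) installs the directing and leaving group for step 4 under basic conditions that cannot harm the ketal.

Step 3
Reactants: 5 4-hydroxyphenylboronic acid pinacol ester
Product: 6 4-(tert-butyldimethylsilyloxy)phenylboronic acid pinacol ester
Conditions: TBSCl, imidazole, DMF, rt
Reagents that add atoms: tert-butyldimethylsilyl chloride, CC(C)(C)[Si](C)(C)Cl
Why: Imidazole-promoted silyl ether formation removes the only acidic proton of the boron partner, which would otherwise quench the organolithium of step 4, and leaves the pinacol boronate untouched.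

Step 4
Reactants: 4 2-(2-methyl-1,3-dioxolan-2-yl)ethyl N,N-diisopropylcarbamate; 6 4-(tert-butyldimethylsilyloxy)phenylboronic acid pinacol ester
Product: 9 (S)-2-{1-[4-(tert-butyldimethylsilyloxy)phenyl]-2-(2-methyl-1,3-dioxolan-2-yl)ethyl}-4,4,5,5-tetramethyl-1,3,2-dioxaborolane, via lithiated carbamate 7 (not isolated), via lithium boronate complex 8 (not isolated)
Conditions: 4 (1.3 equiv), s-BuLi (1.25 equiv), (+)-sparteine (1.3 equiv), Et2O, −78 °C, 5 h; then 6 (1.0 equiv), −78 °C, 1 h; then MgBr2·OEt2, −78 °C → reflux; aq NH4Cl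
Reagents that add atoms: none
Why: sec-Butyllithium bound to (+)-sparteine is guided by the carbamate carbonyl and removes the pro-R proton of the O–CH2 group, giving the dipole-stabilised organolithium 7 (R at C7), which holds its configuration at −78 °C. Boronic ester 6 traps 7 with retention to give the tetracoordinate boronate 8, and on warming with MgBr2·OEt2 ring B shifts from boron to C7 anti to the departing carbamate, with inversion at carbon, so that the C7–aryl and C7–B bonds of 9 arise in one flask. The closest known reaction type is the lithiation–borylation (1,2-metallate rearrangement) of sparteine-lithiated primary O-alkyl carbamates with aryl pinacol boronic esters to secondary benzylic boronic esters. No ring is closed. The one new stereocentre, C7, is set under reagent control by the diamine antipode and relayed by the stereospecific retention–inversion sequence to S. The step needs lithiation only at the O–CH2 group and carbon rather than oxygen migration from boron: the carbamate directs the base, the dioxolane has neither an acidic proton nor a β-leaving group and is of a kind routinely carried through ethereal magnesium bromide in Grignard solutions, the silyl ether has removed the phenolic proton, and the electron-rich aryl group migrates far more readily than a pinacol oxygen.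

Step 5
Reactants: 9 (S)-2-{1-[4-(tert-butyldimethylsilyloxy)phenyl]-2-(2-methyl-1,3-dioxolan-2-yl)ethyl}-4,4,5,5-tetramethyl-1,3,2-dioxaborolane
Product: 10 (S)-1-[4-(tert-butyldimethylsilyloxy)phenyl]-2-(2-methyl-1,3-dioxolan-2-yl)ethanol
Conditions: NaBO3·4H2O, THF/H2O (1:1), rt
Reagents that add atoms: sodium perborate (peroxoborate dimer, water of crystallisation omitted), [Na+].[Na+].O[B-]1(O)OO[B-](O)(O)OO1
Why: In this oxidation of a boronic ester the peroxoborate adds to boron and C7 migrates from boron to oxygen with retention, so the S configuration is kept, while the mildly basic perborate medium should spare the aryl silyl ether and the ketal.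

Step 6
Reactants: 10 (S)-1-[4-(tert-butyldimethylsilyloxy)phenyl]-2-(2-methyl-1,3-dioxolan-2-yl)ethanol
Product: 11 (S)-2-{2-(tert-butyldimethylsilyloxy)-2-[4-(tert-butyldimethylsilyloxy)phenyl]ethyl}-2-methyl-1,3-dioxolane
Conditions: TBSCl (excess), imidazole, DMAP (cat.), DMF, rt
Reagents that add atoms: tert-butyldimethylsilyl chloride, CC(C)(C)[Si](C)(C)Cl
Why: Silyl ether formation at the secondary benzylic alcohol under basic conditions keeps the acid-labile ketal intact, blocks O7 against the enolate chemistry of step 10, and the excess silyl chloride would re-cap any ring B phenol freed in step 5.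

Step 7
Reactants: 11 (S)-2-{2-(tert-butyldimethylsilyloxy)-2-[4-(tert-butyldimethylsilyloxy)phenyl]ethyl}-2-methyl-1,3-dioxolane
Product: 12 (S)-4-(tert-butyldimethylsilyloxy)-4-[4-(tert-butyldimethylsilyloxy)phenyl]butan-2-one
Conditions: PPTS (cat.), acetone/H2O (9:1), 50 °C
Reagents that add atoms: water, O
Why: Acid-catalysed acetal hydrolysis with the weak acid PPTS should free the C5 methyl ketone without cleaving the tert-butyldimethylsilyl ethers or ionising the benzylic C7–O bond, so the stereocentre is untouched.

Step 8
Reactants: 13 ferulic acid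
Product: 15 (E)-3-[4-(tert-butyldimethylsilyloxy)-3-methoxyphenyl]prop-2-enoic acid, via bis-silylated ferulic acid 14 (not isolated)
Conditions: TBSCl (2.5 equiv), imidazole, DMF, rt; then AcOH/THF/H2O (3:1:1), rt
Reagents that add atoms: tert-butyldimethylsilyl chloride, CC(C)(C)[Si](C)(C)Cl
Why: Silylation of both the phenol and the carboxyl group followed by selective hydrolysis of the much more labile silyl ester (silyl ether formation and silyl ester cleavage) leaves only the phenol capped and the E alkene unchanged.

Step 9
Reactants: 15 (E)-3-[4-(tert-butyldimethylsilyloxy)-3-methoxyphenyl]prop-2-enoic acid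
Product: 16 (E)-3-[4-(tert-butyldimethylsilyloxy)-3-methoxyphenyl]-1-(1H-imidazol-1-yl)prop-2-en-1-one
Conditions: CDI, THF, rt; imidazole removed by a brief cold-water wash
Reagents that add atoms: 1,1'-carbonyldiimidazole, O=C(n1ccnc1)n1ccnc1
Why: Carboxyl activation with carbonyldiimidazole gives the N-acylimidazole with loss of CO2 and imidazole under neutral conditions that the aryl silyl ether tolerates, and the isolated imidazolide carries no acidic proton that could quench an enolate.

Step 10
Reactants: 12 (S)-4-(tert-butyldimethylsilyloxy)-4-[4-(tert-butyldimethylsilyloxy)phenyl]butan-2-one; 16 (E)-3-[4-(tert-butyldimethylsilyloxy)-3-methoxyphenyl]-1-(1H-imidazol-1-yl)prop-2-en-1-one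
Product: 18 (1E,7S)-7-(tert-butyldimethylsilyloxy)-1-[4-(tert-butyldimethylsilyloxy)-3-methoxyphenyl]-7-[4-(tert-butyldimethylsilyloxy)phenyl]-3-hydroxyhepta-1,3-dien-5-one (enol form of the 3,5-dione), via lithium enolate 17 (not isolated)
Conditions: LiN(SiMe3)2 (2.2 equiv), THF, −78 °C; then 16 (1.05 equiv), −78 → −40 °C; aq NH4Cl
Reagents that add atoms: none
Why: At −78 °C the hindered amide base deprotonates the methyl group (kinetic enolate formation), the enolate attacks the carbonyl carbon of the acyl imidazolide (Claisen-type C-acylation to a 1,3-diketone) and the second equivalent of base takes up the acidic C4 proton of the product so that no enolate is lost, all without a bond change at C7.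

Step 11
Reactants: 18 (1E,7S)-7-(tert-butyldimethylsilyloxy)-1-[4-(tert-butyldimethylsilyloxy)-3-methoxyphenyl]-7-[4-(tert-butyldimethylsilyloxy)phenyl]-3-hydroxyhepta-1,3-dien-5-one
Product: 19 (1E,7S)-3,7-dihydroxy-1-(4-hydroxy-3-methoxyphenyl)-7-(4-hydroxyphenyl)hepta-1,3-dien-5-one (target CNP0206527.1; enol form of the 3,5-dione)
Conditions: HF·pyridine, pyridine, THF, 0 °C → rt
Reagents that add atoms: none
Why: Fluoride-driven silyl ether cleavage with pyridine-buffered HF·pyridine should free both phenols and O7 under weakly acidic conditions chosen to suppress retro-aldol cleavage and loss of water across C6–C7, with no bond change at C7.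

**Compound list**

1 | ethyl 2-(2-methyl-1,3-dioxolan-2-yl)acetate | CCOC(=O)CC1(C)OCCO1 | starting material
2 | 2-(2-methyl-1,3-dioxolan-2-yl)ethanol | CC1(CCO)OCCO1 | intermediate
3 | N,N-diisopropylcarbamoyl chloride | CC(C)N(C(C)C)C(Cl)=O | starting material
4 | 2-(2-methyl-1,3-dioxolan-2-yl)ethyl N,N-diisopropylcarbamate | CC1(CCOC(=O)N(C(C)C)C(C)C)OCCO1 | intermediate
5 | 4-hydroxyphenylboronic acid pinacol ester | CC1(C)OB(OC1(C)C)c1ccc(O)cc1 | starting material
6 | 4-(tert-butyldimethylsilyloxy)phenylboronic acid pinacol ester | CC1(C)OB(OC1(C)C)c1ccc(O[Si](C)(C)C(C)(C)C)cc1 | intermediate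
7 | (R)-1-lithio-2-(2-methyl-1,3-dioxolan-2-yl)ethyl N,N-diisopropylcarbamate, held as its (+)-sparteine complex | CC1(C[C@@H]([Li])OC(=O)N(C(C)C)C(C)C)OCCO1 | intermediate (not isolated)
8 | lithium (R)-[1-(N,N-diisopropylcarbamoyloxy)-2-(2-methyl-1,3-dioxolan-2-yl)ethyl][4-(tert-butyldimethylsilyloxy)phenyl](pinacolato)borate | CC1(C[C@H](OC(=O)N(C(C)C)C(C)C)[B-]2(OC(C)(C)C(C)(C)O2)c2ccc(O[Si](C)(C)C(C)(C)C)cc2)OCCO1.[Li+] | intermediate (not isolated)
9 | (S)-2-{1-[4-(tert-butyldimethylsilyloxy)phenyl]-2-(2-methyl-1,3-dioxolan-2-yl)ethyl}-4,4,5,5-tetramethyl-1,3,2-dioxaborolane | CC1(C[C@H](B2OC(C)(C)C(C)(C)O2)c2ccc(O[Si](C)(C)C(C)(C)C)cc2)OCCO1 | intermediate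
10 | (S)-1-[4-(tert-butyldimethylsilyloxy)phenyl]-2-(2-methyl-1,3-dioxolan-2-yl)ethanol | CC1(C[C@H](O)c2ccc(O[Si](C)(C)C(C)(C)C)cc2)OCCO1 | intermediate
11 | (S)-2-{2-(tert-butyldimethylsilyloxy)-2-[4-(tert-butyldimethylsilyloxy)phenyl]ethyl}-2-methyl-1,3-dioxolane | CC1(C[C@H](O[Si](C)(C)C(C)(C)C)c2ccc(O[Si](C)(C)C(C)(C)C)cc2)OCCO1 | intermediate
12 | (S)-4-(tert-butyldimethylsilyloxy)-4-[4-(tert-butyldimethylsilyloxy)phenyl]butan-2-one | CC(=O)C[C@H](O[Si](C)(C)C(C)(C)C)c1ccc(O[Si](C)(C)C(C)(C)C)cc1 | intermediate
13 | ferulic acid, (E)-3-(4-hydroxy-3-methoxyphenyl)prop-2-enoic acid | COc1cc(/C=C/C(=O)O)ccc1O | starting material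
14 | tert-butyldimethylsilyl (E)-3-[4-(tert-butyldimethylsilyloxy)-3-methoxyphenyl]prop-2-enoate | COc1cc(/C=C/C(=O)O[Si](C)(C)C(C)(C)C)ccc1O[Si](C)(C)C(C)(C)C | intermediate (not isolated)
15 | (E)-3-[4-(tert-butyldimethylsilyloxy)-3-methoxyphenyl]prop-2-enoic acid | COc1cc(/C=C/C(=O)O)ccc1O[Si](C)(C)C(C)(C)C | intermediate
16 | (E)-3-[4-(tert-butyldimethylsilyloxy)-3-methoxyphenyl]-1-(1H-imidazol-1-yl)prop-2-en-1-one | COc1cc(/C=C/C(=O)n2ccnc2)ccc1O[Si](C)(C)C(C)(C)C | intermediate
17 | lithium (S)-4-(tert-butyldimethylsilyloxy)-4-[4-(tert-butyldimethylsilyloxy)phenyl]but-1-en-2-olate | C=C(O[Li])C[C@H](O[Si](C)(C)C(C)(C)C)c1ccc(O[Si](C)(C)C(C)(C)C)cc1 | intermediate (not isolated)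
18 | (1E,7S)-7-(tert-butyldimethylsilyloxy)-1-[4-(tert-butyldimethylsilyloxy)-3-methoxyphenyl]-7-[4-(tert-butyldimethylsilyloxy)phenyl]-3-hydroxyhepta-1,3-dien-5-one | COc1cc(/C=C/C(O)=C\C(=O)C[C@H](O[Si](C)(C)C(C)(C)C)c2ccc(O[Si](C)(C)C(C)(C)C)cc2)ccc1O[Si](C)(C)C(C)(C)C | intermediate
19 | (1E,7S)-3,7-dihydroxy-1-(4-hydroxy-3-methoxyphenyl)-7-(4-hydroxyphenyl)hepta-1,3-dien-5-one | COc1cc(/C=C/C(O)=C\C(=O)C[C@H](O)c2ccc(O)cc2)ccc1O | target

**Step count and risks**

Total steps: 11. Longest linear sequence: 8 steps (1, 2, 4, 5, 6, 7, 10, 11).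

Steps most likely to fail:

1. Step 4. What may go wrong: a dioxolane oxygen may compete with the diamine for lithium during deprotonation and lower the enantioselection; the 1,2-shift from the carbamate-bearing boronate may be sluggish, so that the complex reverts to its partners on warming; the Lewis acid may open the ketal. Fallback: an independent, reagent-controlled entry to alcohol 10 that forms the C7–aryl bond by ketone synthesis instead of the boron-to-carbon shift. It sets out from ester 1, which with MeNHOMe·HCl and i-PrMgCl in THF at −20 °C should give the Weinreb amide N-methoxy-N-methyl-2-(2-methyl-1,3-dioxolan-2-yl)acetamide F1. Addition of 4-(tert-butyldimethylsilyloxy)phenylmagnesium bromide (from the commercial aryl bromide) should give the aryl ketone 1-[4-(tert-butyldimethylsilyloxy)phenyl]-2-(2-methyl-1,3-dioxolan-2-yl)ethan-1-one F2. Corey–Bakshi–Shibata reduction with the (R)-2-methyl-oxazaborolidine catalyst and BH3·SMe2, the aryl group acting as the large substituent, is expected to give the S alcohol, which is compound 10; the route is rejoined there, before step 6.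

2. Step 10. What may go wrong: proton transfer from the forming diketone to unreacted enolate, enolisation toward C6 followed by β-elimination of the C7 silyloxy group, attack of the amide base on the acyl donor, or O-acylation. Fallback: a two-stage aldol and oxidation sequence that needs only one equivalent of base and no acyl transfer. It sets out from ketone 12, whose kinetic lithium enolate (LDA, THF, −78 °C) is added to the aldehyde (E)-3-[4-(tert-butyldimethylsilyloxy)-3-methoxyphenyl]prop-2-enal F3 (from commercial coniferyl aldehyde with TBSCl and imidazole). This should give, by 1,2-addition, the aldol adduct (1E,7S)-7-(tert-butyldimethylsilyloxy)-1-[4-(tert-butyldimethylsilyloxy)-3-methoxyphenyl]-7-[4-(tert-butyldimethylsilyloxy)phenyl]-3-hydroxyhept-1-en-5-one F4 as a mixture of C3 epimers. Oxidation of this allylic carbinol with Dess–Martin periodinane in CH2Cl2 buffered with NaHCO3 removes the C3 stereocentre and gives compound 18, where the route is rejoined.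

3. Step 11. What may go wrong: during the slow removal of the hindered secondary silyl ether, loss of water across C6–C7 to the fully conjugated curcuminoid, ionisation of the benzylic C7–O bond with racemisation, or retro-aldol cleavage. Fallback: a change of the O7 protecting group to one that leaves under much gentler conditions. It sets out from alcohol 10, which with TESCl and imidazole in DMF should give the triethylsilyl ether (S)-2-{2-[4-(tert-butyldimethylsilyloxy)phenyl]-2-(triethylsilyloxy)ethyl}-2-methyl-1,3-dioxolane F5. PPTS in wet acetone at room temperature should unmask the ketone (S)-4-[4-(tert-butyldimethylsilyloxy)phenyl]-4-(triethylsilyloxy)butan-2-one F6. Acylation of its kinetic lithium enolate with imidazolide 16 as in step 10 should give the diketone (1E,7S)-1-[4-(tert-butyldimethylsilyloxy)-3-methoxyphenyl]-7-[4-(tert-butyldimethylsilyloxy)phenyl]-3-hydroxy-7-(triethylsilyloxy)hepta-1,3-dien-5-one F7. One short treatment with TBAF buffered by an equimolar amount of AcOH in THF at 0 °C should then remove the two aryl silyl ethers and the labile triethylsilyl ether together and give the target 19.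

**Further compounds**

F1 | step 4 | N-methoxy-N-methyl-2-(2-methyl-1,3-dioxolan-2-yl)acetamide | CON(C)C(=O)CC1(C)OCCO1
F2 | step 4 | 1-[4-(tert-butyldimethylsilyloxy)phenyl]-2-(2-methyl-1,3-dioxolan-2-yl)ethan-1-one | CC1(CC(=O)c2ccc(O[Si](C)(C)C(C)(C)C)cc2)OCCO1
F3 | step 10 | (E)-3-[4-(tert-butyldimethylsilyloxy)-3-methoxyphenyl]prop-2-enal | COc1cc(/C=C/C=O)ccc1O[Si](C)(C)C(C)(C)C
F4 | step 10 | (1E,7S)-7-(tert-butyldimethylsilyloxy)-1-[4-(tert-butyldimethylsilyloxy)-3-methoxyphenyl]-7-[4-(tert-butyldimethylsilyloxy)phenyl]-3-hydroxyhept-1-en-5-one (C3 epimers) | COc1cc(/C=C/C(O)CC(=O)C[C@H](O[Si](C)(C)C(C)(C)C)c2ccc(O[Si](C)(C)C(C)(C)C)cc2)ccc1O[Si](C)(C)C(C)(C)C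
F5 | step 11 | (S)-2-{2-[4-(tert-butyldimethylsilyloxy)phenyl]-2-(triethylsilyloxy)ethyl}-2-methyl-1,3-dioxolane | CC1(C[C@H](O[Si](CC)(CC)CC)c2ccc(O[Si](C)(C)C(C)(C)C)cc2)OCCO1
F6 | step 11 | (S)-4-[4-(tert-butyldimethylsilyloxy)phenyl]-4-(triethylsilyloxy)butan-2-one | CC(=O)C[C@H](O[Si](CC)(CC)CC)c1ccc(O[Si](C)(C)C(C)(C)C)cc1
F7 | step 11 | (1E,7S)-1-[4-(tert-butyldimethylsilyloxy)-3-methoxyphenyl]-7-[4-(tert-butyldimethylsilyloxy)phenyl]-3-hydroxy-7-(triethylsilyloxy)hepta-1,3-dien-5-one | COc1cc(/C=C/C(O)=C\C(=O)C[C@H](O[Si](CC)(CC)CC)c2ccc(O[Si](C)(C)C(C)(C)C)cc2)ccc1O[Si](C)(C)C(C)(C)C
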